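All constants are those of an exercise; the result is computed.

The constants below stand at 90 °C, and what we want from them is a share, so we first look for the step that can move that share furthest.

    partner → decomposed reagent (k1 = 3.72 × 10⁻⁴ min⁻¹, Ea1 = 123 kJ mol⁻¹)
    starting material + partner → target (k2 = 1.26 M⁻¹ min⁻¹, Ea2 = 56.0 kJ mol⁻¹)
    starting material + second substrate → cross product (k3 = 4.52 M⁻¹ min⁻¹, Ea3 = 60.0 kJ mol⁻¹)
    second substrate + partner → second product (k4 = 6.17 M⁻¹ min⁻¹, Ea4 = 48.0 kJ mol⁻¹)
    target ⇌ isomer of the product (K5 = 1.2, k5 = 0.00665 min⁻¹, Ea5 = 101 kJ mol⁻¹, ΔH5 = −13.0 kJ mol⁻¹)
    (constants at 90 °C)

- elm: starting material 0.012 M; partner 1.30 equiv; second substrate 0.200 equiv; temperature 60 °C; time 12 h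
- birch: starting material 0.012 M; partner 1.30 equiv; second substrate 0.200 equiv; temperature 90 °C; time 12 h

* the best flask by share of target in all that became target or cross product or isomer of the product; "all alike" if 1.5 percentage points covers them all (elm / birch / all alike)
* share of target in all that became target or cross product or isomer of the product, elm
* share of target in all that became target or cross product or isomer of the product, birch

- constants are those at 90 °C; use the activation energies and enthalpies for any other temperature

Target turns into isomer of the product, so we count half-lives. At 90 °C the forward step gives target a half-life of 1.74 h, which puts 6.91 forward half-lives into the birch run, and this count of forward half-lives in the run is what we carry. The forward step is 20 times slower in elm, so elm holds 0.340 of them, far fewer than birch.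

That half-life is shorter than the run, so birch should reach equilibrium, thermodynamic control against the kinetic control in elm, and target should be 45.5% of target plus isomer of the product. But target made late is young. Against that, starting material in birch, reckoned as meeting partner at equal concentrations, has a half-life of 1.10 h, short against the run, and this reckoning leaves 8.41% of it unreacted.

The share also counts cross product. At the start of birch, second substrate goes to second product 1.8 times as fast as to cross product. Can that starting ratio be trusted? Partner at its charge gives second substrate a lifetime of about 10.4 min, shorter than the half-life of starting material, so the ratio should barely drift while second substrate is consumed. Cross product is then 0.0721 equiv, and the birch share comes to 41.9%.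

In elm, the same half-life of starting material stretches by a factor of 5.3 to 5.86 h, and the reckoning leaves 32.8% unreacted. That estimate for elm is on the high side, because partner is charged at 1.30 equiv, more than the equal amount we reckoned with. Cooling shifts the split of second substrate to 2.54, so cross product is 0.0565 equiv.

Should the whole count of 0.340 apply to target in elm? No, since target is born throughout the run. The half-life of starting material in elm is shorter than the run, so we let formation lean to the early hours and take the mean age of target as 0.667 of the run. That turns 14.5% of it into isomer of the product, with the back reaction neglected. The elm share is then 78.3%.

The forecast named elm, with 80% for elm and 42.5% for birch, on the ground that “at 60 °C the isomer barely forms”. The simulation gives elm, with 79.5% for elm and 42.6% for birch, against our 78.3% and 41.9%.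

In birch the forward half-life of target at 0.796 h is 1.7 h, short against the run of 12 h, and at 12.0 h target stands at 41.5% of the starting material charged beside 48.9% isomer of the product, while elm, with 0.340 such half-lives, holds 60.7% target beside 10.0% isomer of the product. Read at 5.0 h, after 2.87 half-lives, the birch flask holds 42.1% target beside 41.0% isomer of the product, a share of 46.7%.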